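# Synthesis plan for CNP0234478.2: 9α-hydroxy-6α-[(2E,4E,6E)-octa-2,4,6-trienoyloxy]-12-oxodrim-7-en-11-oic acid (16)

## The problem

The target 16 is a drimane: a trans-fused decalin (rings A and B) with the C4 gem-dimethyl group and the angular C10 methyl. In ring B every carbon except C5 and C10 is functionalised: C6 carries the (2E,4E,6E)-octatrienoate, C7=C8 is conjugated with the C12 aldehyde, and C9 carries a tertiary hydroxyl and the C11 carboxylic acid. There are four stereocentres: C5 and C10 define the ring fusion, and C6 and C9 are carbinol centres that face each other 1,4 across ring B with both oxygens on the α face, opposite to the C10 methyl. C5 and C10 are therefore the natural control elements, because the axial C10 methyl and the 4β-methyl screen the β face, so an external reagent will place its atom α at C6 and at C9. The same bias is a trap at C6: hydride also arrives from the α face, a C6 ketone gives the 6β-alcohol, and the 6α-oxygen would then need an inversion at a hindered axial position with H5 antiperiplanar and ready for elimination. The fragile parts are the triene ester (oxidants, selenium dioxide, radicals, strong base), the γ-acyloxy enal, and the 1,4-related aldehyde/acid pair next to a tertiary allylic alcohol, so the triene must arrive late and the last unmasking must be mild. The key step is possible because C1–C10 with the C4 gem-dimethyl, C5–H, the C10 methyl, C8–C12 and C9–C11 are a head-to-tail farnesyl chain folded through C4–C5 and C9–C10, with its terminal oxygen at C11 and its last alkene at C7=C8.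

## Retrosynthesis

**16 ⇒ 15 (no skeletal cut).** The C11 acid and the C12 aldehyde are disguised as a tert-butyl ester and a 1,3-dioxolane in 15. A methyl ester is ruled out because its saponification would also cleave the C6 triene ester; the tert-butyl group leaves by alkyl–oxygen fission under acid. The forward reaction must remove both masks in one acid treatment without ionising the allylic C6 ester.

**15 ⇒ 13 + 14 (C6–O acyl bond).** Cutting the ester last keeps (2E,4E,6E)-octa-2,4,6-trienoic acid 14 out of all oxidation, base and photochemical steps. The precursor, diol acetal 13, has one secondary equatorial hydroxyl (6α) and one tertiary hydroxyl (9α), so a carbodiimide esterification only has to tell these apart and must proceed with retention.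

**13 ⇒ 11 through 12 (C6–O and C9–O together).** The two cis α-oxygens across ring B are the retron of a singlet-oxygen [4+2] adduct of ring B diene 11 (endoperoxide 12). The neighbouring option is to install them separately, by enolate hydroxylation at C9 and by allylic oxidation then reduction at C6. That delivers the 6β-alcohol and forces a Mitsunobu inversion at an axial hydroxyl flanked by two syn-axial methyl groups. The combined cut asks only that singlet oxygen approach the diene anti to the C10 methyl, and it sets both centres in one step.

**11 ⇒ 8 (C6–H and C9–H).** Diene 11 is the dehydrogenation product of the β,γ-unsaturated ester 8. C9–H is α to the ester and allylic, so the dienolate of 8 can be halogenated and the halide eliminated. The C9 configuration of the cyclase product is given up here on purpose, because step 7 rebuilds it.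

**8 ⇒ 7 ⇒ 5 (C12–O).** The dioxolane in 8 comes from enal 7, and 7 from selenium dioxide oxidation of the C12 methyl of tert-butyl drim-7-en-11-oate 5. The oxidation is placed here because the trisubstituted alkene of 5 is still electron-rich and carries no allylic oxygen. Later, the alkene is flanked by two oxygenated carbons and the triene would compete. The acetal also keeps the aldehyde away from the base of step 6 and keeps the diene of step 7 from becoming electron-poor.

**5 ⇒ 4 ⇒ 2 (C11 oxidation level).** Ester 5 comes from drim-7-en-11-oic acid 4, and 4 from (−)-drimenol 2 by oxidation of the primary alcohol. No carbon is added; the forward steps must not move the 7,8-alkene into conjugation.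

**2 ⇒ 1 (C4–C5 and C9–C10).** Both rings of 2 open to (2E,6E)-farnesol 1, which already holds all fifteen carbons and the C11 oxygen. A proton-initiated cyclase is asked to fold the chain chair–chair, form the two bonds, and end the cascade by loss of the C7 proton. No chemical step precedes it.

## Roads not taken

**Alternative 1:** Ring A is cut at C1–C10 and C4–C5, leading back to 4-methylpenta-1,3-diene A1 and 2,6-dimethyl-1,4-benzoquinone A2. A chiral oxazaborolidinium Lewis acid would promote the Diels–Alder addition of A1 to one alkene of A2, and base would epimerise C5 to give the trans-fused ene-dione A3.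
- Merits: two cheap achiral components, one catalytic asymmetric step, no enzyme, and a ring B that already carries oxygen at C6 and C9 and the C8 methyl. In oxidation state A3 is ahead of drimenol 2.
- Weak points:
  - The diene terminus bears two methyl groups, which disfavours the s-cis conformer and requires a bond between a fully substituted carbon and C5.
  - The C9 ketone must accept C11 on the β face, next to the axial C10 methyl, whereas nucleophiles will add from the α face and give the 9-epimer.
  - The C6 ketone reduces to the 6β-alcohol, so the inversion problem returns.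
  - The extra C2=C3 alkene must be hydrogenated beside the ene-dione alkene, and C12 is still a methyl group.
- Comparison: the chosen plan spends three redox steps on C11 and C12 that A3 partly saves, but it uses the facial bias of the decalin at both C6 and C9, whereas this road must fight it twice.

**Alternative 2:** Ring B is cut at C8–C9. Precursor A4 is a ring A cyclohexane whose C10 carries the methyl group and an α-keto tert-butyl ester (C9, C11), and whose C5 carries the chain C6(OSiEt3)–C7H=C8(I)–C12H(OEt)2 with a (Z)-vinyl iodide. CrCl2 (divalent chromium) with catalytic NiCl2 would generate a vinylchromium species that adds to the C9 ketone (Nozaki–Hiyama–Kishi closure) to give A5.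
- Merits: A5 is the most advanced intermediate of any plan considered. C6, C9, C11 and C12 stand at their final oxidation states with orthogonal protection; only desilylation, acylation and acidolysis remain. In redox economy and predictability of the endgame this road is better than the chosen one, which still needs C–H oxidations after ring formation.
- Weak points: A4 has three stereocentres on a monocyclic ring (quaternary C10, C5, the C6 carbinol) and a geometrically defined iodide, none from a pool compound, so a long sequence precedes the closure. The closure adds a hindered vinyl nucleophile to a ketone next to a quaternary carbon, and the 9α-configuration rests on a facial preference that is not obviously favourable.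
- Comparison: the chosen plan reaches the bicycle with C5 and C10 in one operation from a commodity terpene alcohol and sets C6 and C9 together under control of the angular methyl.

**Alternative 3:** Both rings are cut at once, at C5–C10 and C8–C9, opening the decalin to the acyclic triene A6. A6 is an (E)-4-oxo-enoyl oxazolidinone (C9=C10, methyl on C10) tethered through C1–C4 to an (E,E)-diene (C5=C6–C7=C8) ending in the silylated C12 alcohol. A chiral divalent-copper Lewis acid (Cu(OTf)2 with a bis(oxazoline) ligand) bound to the imide would effect the intramolecular Diels–Alder reaction to the trans-fused bicycle A7.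
- Merits: both rings and four stereocentres from an achiral chain in one catalytic step, no biocatalysis, and C12 already oxygenated, which the chosen plan must achieve with selenium dioxide.
- Weak points: the C5–C10 bond forms between a fully substituted dienophile carbon and a neopentylic diene terminus. The C1 ketone has no counterpart in the target and must be removed. The alkene ends at C6=C7 instead of C7=C8. C6 and C9 are unoxygenated, so the whole oxidation problem of ring B remains, and the C8 stereocentre is destroyed again.
- Comparison: counting the synthesis of A6 and the corrections after A7, this is the longest road. The chosen plan offers an equally short ring construction that delivers exactly the carbon skeleton with no superfluous oxygen.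

Key step: step 1

Remark on numbering: drimane numbering is used (C1–C10 decalin, C11 on C9, C12 on C8); α is the face opposite to the C10 methyl, and all compounds from 2 on are 5α-H, 10β-methyl.
Remark on the target: 16 is treated as the open 12-aldehyde 11-acid as drawn; ring–chain tautomerism to the hydroxy-lactone is taken as a property of the same compound.
Remark on supply: (2E,6E)-farnesol 1 and (2E,4E,6E)-octa-2,4,6-trienoic acid 14 are taken to be purchasable.

## Route

Step 1
Reactants: 1 (2E,6E)-farnesol
Product: 2 (−)-drimenol
Conditions: E. coli whole cells expressing a squalene–hopene cyclase variant (Alicyclobacillus acidocaldarius), citrate buffer pH 6.0, 2-hydroxypropyl-β-cyclodextrin, 30 °C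
Reagents that add atoms: none
Why: Squalene–hopene cyclases are proton-initiated terpene cyclases whose active-site acid protonates the terminal trisubstituted alkene of a polyprenyl chain; the closest known reaction type is the cyclisation of farnesol and homofarnesol to drimane- and ambrox-type bicycles by these enzymes and their variants. Protonation at C3 gives the C4 cation, which is captured by C5 of the central alkene (ring A, 6-endo cation–olefin closure), and the resulting C10 cation is captured by C9 of the allylic alkene (ring B, 6-endo), both within a pre-organised chair–chair fold. Anti addition across the two E alkenes turns alkene geometry into the trans ring fusion, so C10 (β-methyl) and C5 (α-hydrogen) are set by the fold and the E geometry, and C9 by the equatorial placement of the CH2OH-bearing terminus; the absolute sense comes from the chiral active site. The C8 cation is quenched by loss of the C7 proton to give the endocyclic 7,8-alkene. The step needs regioselective termination (7,8-alkene rather than the exocyclic 8(12)-alkene or water capture at C8), which is what the variant is chosen for. The substrate secures initiation through its terminal isopropylidene group, and its free allylic alcohol is tolerated because this enzyme class protonates an alkene and does not ionise an allylic leaving group. Only C5 and C10 are carried to the target; C9 is deliberately flattened in step 6 and re-set in step 7.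

Step 2
Reactants: 2 (−)-drimenol
Product: 4 drim-7-en-11-oic acid, via drim-7-en-11-al 3 (not isolated)
Conditions: TEMPO (cat.), PhI(OAc)2, CH2Cl2, rt; then t-BuOH/H2O, 2-methyl-2-butene, NaH2PO4, NaClO2, rt
Reagents that add atoms: sodium chlorite, [Na+].[O-]Cl=O
Why: TEMPO/PhI(OAc)2 oxidises the neopentyl-type primary alcohol to the aldehyde without touching the alkene, and Pinnick oxidation with a hypochlorite scavenger takes the unconjugated aldehyde to the acid in a buffered medium that does not move the 7,8-alkene into conjugation.

Step 3
Reactants: 4 drim-7-en-11-oic acid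
Product: 5 tert-butyl drim-7-en-11-oate
Conditions: Me2NCH(Ot-Bu)2, toluene, 80 °C
Reagents that add atoms: N,N-dimethylformamide di-tert-butyl acetal, CN(C)C(OC(C)(C)C)OC(C)(C)C
Why: Esterification by O-alkylation of the carboxylate with the formamide acetal does not require attack at the hindered carbonyl carbon and uses no strong acid that could shift the alkene; the tert-butyl ester tolerates the later enolate, oxidation and photooxygenation steps.

Step 4
Reactants: 5 tert-butyl drim-7-en-11-oate
Product: 7 tert-butyl 12-oxodrim-7-en-11-oate, via C12 allylic alcohol 6 (not isolated)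
Conditions: SeO2, 1,4-dioxane, 80 °C
Reagents that add atoms: selenium dioxide, O=[Se]=O
Why: Riley allylic oxidation: the ene reaction places selenium at C7 and takes hydrogen from a substituent of the more substituted alkene carbon C8, where the C12 methyl reacts in preference to the tertiary C9–H; the [2,3]-shift gives the C12 alcohol, which is oxidised on to the conjugated aldehyde, as known for drimenyl esters.

Step 5
Reactants: 7 tert-butyl 12-oxodrim-7-en-11-oate
Product: 8 tert-butyl 12,12-(ethylenedioxy)drim-7-en-11-oate
Conditions: (TMSOCH2)2, TMSOTf (cat.), CH2Cl2, −78 → −20 °C; pyridine quench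
Reagents that add atoms: 1,2-bis(trimethylsilyloxy)ethane, C[Si](C)(C)OCCO[Si](C)(C)C
Why: Noyori acetalisation converts enals into dioxolanes at low temperature without double-bond migration; the acetal shields the aldehyde from the base of step 6 and keeps the ring B diene of step 7 from becoming electron-poor.

Step 6
Reactants: 8 tert-butyl 12,12-(ethylenedioxy)drim-7-en-11-oate
Product: 11 tert-butyl 12,12-(ethylenedioxy)drima-6,8-dien-11-oate, via potassium dienolate 9 (not isolated), via 7α-bromide 10 (not isolated)
Conditions: KN(SiMe3)2, THF, −78 → −40 °C; BrCl2C–CCl2Br, −78 °C; then DBU, 0 °C → rt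
Reagents that add atoms: none
Why: Enolate halogenation followed by dehydrohalogenation: deprotonation at C9 (α to the ester and allylic) gives dienolate 9, which takes up electrophilic bromine at its less hindered γ terminus C7 from the α face, and the axial 7α-bromide is antiperiplanar to the axial 6β-hydrogen, so DBU effects E2 elimination to the ester-conjugated diene. Attack at either terminus of the dienolate leads to the same diene after elimination, and the C9 stereocentre is intentionally erased.

Step 7
Reactants: 11 tert-butyl 12,12-(ethylenedioxy)drima-6,8-dien-11-oate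
Product: 13 tert-butyl 12,12-(ethylenedioxy)-6α,9α-dihydroxydrim-7-en-11-oate, via 6α,9α-endoperoxide 12 (not isolated)
Conditions: O2, tetraphenylporphyrin (cat.), hν (white LED), CH2Cl2, −20 °C; then thiourea, MeOH, rt
Reagents that add atoms: dioxygen (as singlet oxygen), O=O
Why: Singlet oxygen adds to the s-cis ring B diene in a [4+2] cycloaddition (as with ergosterol, levopimaric acid or α-terpinene) from the α face, opposite to the axial C10 methyl and the 4β-methyl, so both new C–O bonds (C6 and C9) are α and cis to each other. Thiourea then reduces the O–O bond to the cis-2-ene-1,4-diol without touching acetal or ester.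

Step 8
Reactants: 13 tert-butyl 12,12-(ethylenedioxy)-6α,9α-dihydroxydrim-7-en-11-oate; 14 (2E,4E,6E)-octa-2,4,6-trienoic acid
Product: 15 tert-butyl 12,12-(ethylenedioxy)-9α-hydroxy-6α-[(2E,4E,6E)-octa-2,4,6-trienoyloxy]drim-7-en-11-oate
Conditions: DIC, DMAP (cat.), CH2Cl2, 0 °C → rt
Reagents that add atoms: none
Why: Steglich esterification acylates the secondary equatorial 6α-hydroxyl with retention, while the tertiary 9α-hydroxyl between C10 and the ester does not react; the triene acid enters only after all oxidations are done.

Step 9
Reactants: 15 tert-butyl 12,12-(ethylenedioxy)-9α-hydroxy-6α-[(2E,4E,6E)-octa-2,4,6-trienoyloxy]drim-7-en-11-oate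
Product: 16 9α-hydroxy-6α-[(2E,4E,6E)-octa-2,4,6-trienoyloxy]-12-oxodrim-7-en-11-oic acid
Conditions: TFA/CH2Cl2/H2O (10:10:1), 0 °C → rt
Reagents that add atoms: water, O
Why: Aqueous trifluoroacetic acid cleaves the tert-butyl ester by alkyl–oxygen fission (loss of isobutene) and hydrolyses the dioxolane to the conjugated aldehyde in one operation. The allylic C6 ester and the tertiary C9 alcohol should resist ionisation because either cation would sit next to or in conjugation with an electron-withdrawing carbonyl or acetal carbon.

## Compound list

1 | (2E,6E)-farnesol | CC(C)=CCC/C(C)=C/CC/C(C)=C/CO | starting material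
2 | (−)-drimenol, (5S,9S,10S)-drim-7-en-11-ol | C1C=C(C)[C@H](CO)[C@@]2(C)CCCC(C)(C)[C@H]12 | intermediate
3 | drim-7-en-11-al (9β-formyl, 9α-H) | C1C=C(C)[C@H](C=O)[C@@]2(C)CCCC(C)(C)[C@H]12 | intermediate
4 | drim-7-en-11-oic acid | C1C=C(C)[C@H](C(=O)O)[C@@]2(C)CCCC(C)(C)[C@H]12 | intermediate
5 | tert-butyl drim-7-en-11-oate | C1C=C(C)[C@H](C(=O)OC(C)(C)C)[C@@]2(C)CCCC(C)(C)[C@H]12 | intermediate
6 | tert-butyl 12-hydroxydrim-7-en-11-oate | C1C=C(CO)[C@H](C(=O)OC(C)(C)C)[C@@]2(C)CCCC(C)(C)[C@H]12 | intermediate
7 | tert-butyl 12-oxodrim-7-en-11-oate | C1C=C(C=O)[C@H](C(=O)OC(C)(C)C)[C@@]2(C)CCCC(C)(C)[C@H]12 | intermediate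
8 | tert-butyl 12,12-(ethylenedioxy)drim-7-en-11-oate (C8 carries a 1,3-dioxolan-2-yl group) | C1C=C(C3OCCO3)[C@H](C(=O)OC(C)(C)C)[C@@]2(C)CCCC(C)(C)[C@H]12 | intermediate
9 | potassium dienolate of 8 (C11=C9 enolate, C7=C8 alkene) | C1C=C(C3OCCO3)C(=C([O-])OC(C)(C)C)[C@@]2(C)CCCC(C)(C)[C@H]12.[K+] | intermediate
10 | tert-butyl 7α-bromo-12,12-(ethylenedioxy)drim-8-en-11-oate | C1[C@@H](Br)C(C3OCCO3)=C(C(=O)OC(C)(C)C)[C@@]2(C)CCCC(C)(C)[C@H]12 | intermediate
11 | tert-butyl 12,12-(ethylenedioxy)drima-6,8-dien-11-oate | C1=CC(C3OCCO3)=C(C(=O)OC(C)(C)C)[C@@]2(C)CCCC(C)(C)[C@H]12 | intermediate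
12 | tert-butyl 6α,9α-epidioxy-12,12-(ethylenedioxy)drim-7-en-11-oate | O3[C@H]1C=C(C4OCCO4)[C@](O3)(C(=O)OC(C)(C)C)[C@@]2(C)CCCC(C)(C)[C@H]12 | intermediate
13 | tert-butyl 12,12-(ethylenedioxy)-6α,9α-dihydroxydrim-7-en-11-oate | O[C@H]1C=C(C3OCCO3)[C@](O)(C(=O)OC(C)(C)C)[C@@]2(C)CCCC(C)(C)[C@H]12 | intermediate
14 | (2E,4E,6E)-octa-2,4,6-trienoic acid | C/C=C/C=C/C=C/C(=O)O | starting material
15 | tert-butyl 12,12-(ethylenedioxy)-9α-hydroxy-6α-[(2E,4E,6E)-octa-2,4,6-trienoyloxy]drim-7-en-11-oate | C/C=C/C=C/C=C/C(=O)O[C@H]1C=C(C3OCCO3)[C@](O)(C(=O)OC(C)(C)C)[C@@]2(C)CCCC(C)(C)[C@H]12 | intermediate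
16 | 9α-hydroxy-6α-[(2E,4E,6E)-octa-2,4,6-trienoyloxy]-12-oxodrim-7-en-11-oic acid | C/C=C/C=C/C=C/C(=O)O[C@H]1C=C(C=O)[C@](O)(C(=O)O)[C@@]2(C)CCCC(C)(C)[C@H]12 | target

## Step count and least certain steps

Total step count: 9. Longest linear sequence: 9 steps (1 → 16); 14 is used as purchased.

**Step 1 (key step).** The cationic cascade may terminate wrongly (loss of a C12 proton, or capture of water at C8), and turnover may be low, because the active site evolved for squalene and binds the short C15 alcohol loosely. Fallback: it sets out from 1. Chlorination (N-chlorosuccinimide, Me2S) gives (2E,6E)-farnesyl chloride F1. Displacement with tris(tetrabutylammonium) hydrogen diphosphate gives (2E,6E)-farnesyl diphosphate F2. A recombinant drimenol synthase, which cyclises the diphosphate by the same two bond formations and hydrolyses the phosphate ester, then returns to the route at 2.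

**Step 6.** Bromine transfer to the hindered dienolate may be inefficient (proton exchange between the product and unreacted enolate, or single-electron side reactions). The diene may also drift out of conjugation or epimerise at C5 through vinylogous deprotonation under base. Fallback: it sets out from 8. The potassium dienolate is oxidised with 2-(phenylsulfonyl)-3-phenyloxaziridine to tert-butyl 12,12-(ethylenedioxy)-9α-hydroxydrim-7-en-11-oate F3, the enolate hydroxylation familiar from 9-hydroxydrimane chemistry. F3 is dehydrated with SOCl2/pyridine (chlorosulfite formation, allylic transposition of chlorine to C7, loss of HCl towards C6), which returns at 11.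

**Step 7.** The ene reaction (hydrogen abstraction at C5 or at the acetal carbon) may compete, or the cycloaddition may simply be slow, because the diene carries an ester at one terminus between two fully substituted carbons. Facial selectivity is the lesser concern. Fallback: it sets out from 5 and installs the two oxygens one at a time.
- 5 is hydroxylated through its potassium enolate with the same oxaziridine to tert-butyl 9α-hydroxydrim-7-en-11-oate F4.
- Allylic oxidation with t-BuOOH and catalytic Rh2(cap)4 (dirhodium tetrakis(caprolactamate)) gives tert-butyl 9α-hydroxy-6-oxodrim-7-en-11-oate F5. This radical method leaves the tertiary allylic alcohol alone, where hexavalent chromium would risk oxidative transposition.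
- NaBH4/CeCl3 reduction from the open α face gives tert-butyl 6β,9α-dihydroxydrim-7-en-11-oate F6.
- SeO2 oxidises C12 to give tert-butyl 6β,9α-dihydroxy-12-oxodrim-7-en-11-oate F7.
- Mitsunobu esterification with 14 (PPh3, DIAD) inverts C6 to give tert-butyl 9α-hydroxy-6α-[(2E,4E,6E)-octa-2,4,6-trienoyloxy]-12-oxodrim-7-en-11-oate F8.
- Trifluoroacetic acid removes the tert-butyl group and returns at 16.

This sequence is kept in reserve because its inversion at the axial, doubly flanked 6β-hydroxyl competes with elimination towards C5.

**Step 9.** Prolonged strong acid may ionise the allylic C6 ester or dehydrate the tertiary alcohol. Hydrolysis may also stall at mixed acetal or lactol ethers when the oxocarbenium ion is captured by the neighbouring carboxyl group. Fallback: it sets out from 15 and separates the two unmaskings. The dioxolane is exchanged under near-neutral conditions (PPTS, wet acetone) to tert-butyl 9α-hydroxy-6α-[(2E,4E,6E)-octa-2,4,6-trienoyloxy]-12-oxodrim-7-en-11-oate F9 (the same structure as F8). The tert-butyl ester is then cleaved with the Lewis acid ZnBr2 in CH2Cl2 instead of a protic acid, which returns at 16.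

## Further compounds

F1 | step 1 | (2E,6E)-farnesyl chloride | CC(C)=CCC/C(C)=C/CC/C(C)=C/CCl
F2 | step 1 | (2E,6E)-farnesyl diphosphate (free acid form) | CC(C)=CCC/C(C)=C/CC/C(C)=C/COP(=O)(O)OP(=O)(O)O
F3 | step 6 | tert-butyl 12,12-(ethylenedioxy)-9α-hydroxydrim-7-en-11-oate | C1C=C(C3OCCO3)[C@](O)(C(=O)OC(C)(C)C)[C@@]2(C)CCCC(C)(C)[C@H]12
F4 | step 7 | tert-butyl 9α-hydroxydrim-7-en-11-oate | C1C=C(C)[C@](O)(C(=O)OC(C)(C)C)[C@@]2(C)CCCC(C)(C)[C@H]12
F5 | step 7 | tert-butyl 9α-hydroxy-6-oxodrim-7-en-11-oate | O=C1C=C(C)[C@](O)(C(=O)OC(C)(C)C)[C@@]2(C)CCCC(C)(C)[C@H]12
F6 | step 7 | tert-butyl 6β,9α-dihydroxydrim-7-en-11-oate | O[C@@H]1C=C(C)[C@](O)(C(=O)OC(C)(C)C)[C@@]2(C)CCCC(C)(C)[C@H]12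
F7 | step 7 | tert-butyl 6β,9α-dihydroxy-12-oxodrim-7-en-11-oate | O[C@@H]1C=C(C=O)[C@](O)(C(=O)OC(C)(C)C)[C@@]2(C)CCCC(C)(C)[C@H]12
F8 | step 7 | tert-butyl 9α-hydroxy-6α-[(2E,4E,6E)-octa-2,4,6-trienoyloxy]-12-oxodrim-7-en-11-oate | C/C=C/C=C/C=C/C(=O)O[C@H]1C=C(C=O)[C@](O)(C(=O)OC(C)(C)C)[C@@]2(C)CCCC(C)(C)[C@H]12
F9 | step 9 | tert-butyl 9α-hydroxy-6α-[(2E,4E,6E)-octa-2,4,6-trienoyloxy]-12-oxodrim-7-en-11-oate | C/C=C/C=C/C=C/C(=O)O[C@H]1C=C(C=O)[C@](O)(C(=O)OC(C)(C)C)[C@@]2(C)CCCC(C)(C)[C@H]12
A1 | alternative 1 | 4-methylpenta-1,3-diene | C=CC=C(C)C
A2 | alternative 1 | 2,6-dimethyl-1,4-benzoquinone | CC1=CC(=O)C=C(C)C1=O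
A3 | alternative 1 | trans-2,5,5,8a-tetramethyl-4a,5,8,8a-tetrahydronaphthalene-1,4-dione | O=C1C=C(C)C(=O)[C@@]2(C)CC=CC(C)(C)[C@H]12
A4 | alternative 2 | tert-butyl 2-{2-[(Z)-4,4-diethoxy-3-iodo-1-(triethylsilyloxy)but-2-enyl]-1,3,3-trimethylcyclohexyl}-2-oxoacetate (8,9-seco precursor of A5) | CC[Si](CC)(CC)O[C@@H](/C=C(\I)C(OCC)OCC)[C@H]1C(C)(C)CCC[C@]1(C)C(=O)C(=O)OC(C)(C)C
A5 | alternative 2 | tert-butyl 12,12-diethoxy-9α-hydroxy-6α-(triethylsilyloxy)drim-7-en-11-oate | CC[Si](CC)(CC)O[C@H]1C=C(C(OCC)OCC)[C@](O)(C(=O)OC(C)(C)C)[C@@]2(C)CCCC(C)(C)[C@H]12
A6 | alternative 3 | 3-[(2E,8E,10E)-12-(tert-butyldimethylsilyloxy)-3,7,7-trimethyl-4-oxododeca-2,8,10-trienoyl]oxazolidin-2-one | O=C1OCCN1C(=O)/C=C(\C)C(=O)CCC(C)(C)/C=C/C=C/CO[Si](C)(C)C(C)(C)C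
A7 | alternative 3 | 3-[12-(tert-butyldimethylsilyloxy)-1-oxodrim-6-en-11-oyl]oxazolidin-2-one (trans-fused, 8β-CH2OSi, 9β-acyl) | C1=C[C@H](CO[Si](C)(C)C(C)(C)C)[C@H](C(=O)N3CCOC3=O)[C@@]2(C)C(=O)CCC(C)(C)[C@H]12
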